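## The problem

- Target 29 is (2S)-naringenin carrying an (S)-1-methylpiperidin-2-yl group on C6. Phloroglucinol ring A is fused to dihydropyranone ring C along C4a–C8a, ring B sits on C2, and the piperidine is attached through a C6–C2'' bond lying between the two phenolic carbons C5 and C7.
- The C6–C2'' bond is the hard one. It joins a nitrogen-bearing stereogenic sp3 carbon to a doubly ortho-oxygenated aromatic carbon; amidoalkylation of a phloroglucinol would give racemate, and arylation of a piperidine would have to force a very hindered coupling.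
- C2 and C2'' are separated by the whole of ring A and cannot control each other. C2'' is best taken from the chiral pool, and C2 from a reagent-controlled or stereospecific step.
- C2 is fragile. Base opens ring C by retro-oxa-Michael reaction to the chalcone, and before ring C exists a free 4'-hydroxyl would make the benzylic C2–O bond a quinone-methide precursor.
- C2''–N is a benzylic bond on a very electron-rich ring. It can ionise under acid when nitrogen is acylated, and it can leave by retro-Mannich elimination once the flanking hydroxyls are free. The nitrogen is therefore best carried through acid as a protonated tertiary amine, and the phenols freed last under neutral conditions.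
- Ring A is nucleophilic at C8, so N-methylation with an aldehyde cannot be done on the free phenols.
- The enabling feature is the 1,3,5-trioxygenated ring A with C6 between two C–O carbons. C5 with its oxygen and C6 are the two carbons of an ynol ether, C5 being the former carboxyl carbon of N-Boc-L-pipecolic acid 1 and C6 a one-carbon insertion. C7, C8, C8a and C4a, with the oxygens on C7 and C8a, are the four carbons of a 3-alkoxycyclobutenone. Ring A can thus be grown onto the intact stereocentre.

## Retrosynthesis

**29 to 28.** The three benzyl–oxygen bonds are cut last: the ethers on O5 and O7 and the benzyl carbonate on O4'. Neutral hydrogenolysis avoids both base (C2) and acid (C2''–N), and the N-methyl group is already in place, so no aldehyde meets the free phloroglucinol. The forward step must cleave benzyl groups faster than the cyclic benzylic C2–O1 and C2''–N bonds.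

**28 to 25 (through 26 and 27).** C4–C4a is cut as an intramolecular Friedel–Crafts acylation. Closing O1–C2 last would need base and leave C2 uncontrolled. Here C2 is already set and is a bystander. Ring A of 25 is symmetric about the C6–C8a axis, so both ortho carbons give the same product. The forward step must acylate faster than the benzylic ether ionises; the electron-withdrawing carbonate on ring B serves that purpose.

**25 to 18 and 24.** O1–C2 is cut as a Mitsunobu etherification with inversion. This splits the molecule into two fragments, each carrying one stereocentre from its own source. Alcohol 24 comes from keto ester 23 by asymmetric transfer hydrogenation, 23 from acid 20 (through 21 and 22), and 20 from 4-hydroxybenzoic acid 19. The forward step needs SN2 displacement to win over elimination and ionisation.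

**18 to 17, 16 and 13 (through 14 and 15).** No skeletal bond is cut; this is the oxygen and nitrogen bookkeeping.
- Desilylation of 13 and double benzylation make O5 and O7 identical (16).
- Hydride reduction turns the carbamate into the N-methyl amine (17) before any acid is used.
- The 4-methoxybenzyl (PMB) ether on O8a is then removed by acid while nitrogen is protonated, giving phenol 18.
- An oxidative PMB cleavage is avoided because 18 is a para-alkylphenol that an oxidant could take on to a quinone methide at C2''.

**13 to 5 and 8.** This is the key cut. C6–C7, C4a–C5 and C7–C8 are cut at once, dissolving ring A into siloxyalkyne 5 and cyclobutenone 8 (through 9 to 12). Against a C6–C2'' cut, no bond is ever made at the hindered aromatic carbon, and C2'' stays out of the reacting array. The forward reaction must deliver one regiochemistry (C6 between the new hydroxyl and the silyloxy carbon) and leave O8a distinguishable from O5 and O7.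

**5 to 2 and 1 (through 3 and 4); 8 to 6 and 7.** The ynol ether comes from methyl ester 2 by Kowalski homologation and O-silylation of ynolate 4, and 2 from acid 1. Cyclobutenone 8 comes from 3-ethoxycyclobutenone 6 and 4-methoxybenzyl alcohol 7 by alkoxy exchange.

## Roads not taken

**Alternative 1:** The cut is C4–C4a. The (S)-aryloxy acid A2, after carboxyl activation, acylates the ortho carbon and gives the protected flavanone A1.
- Merits: C2 is transferred stereospecifically from a carbinol, the symmetric ring removes any regiochemical question, the fragments are convergent, and an electron-poor ester on ring B guards the benzylic ether.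
- Weak points: as a strategy it presupposes the 6-(piperidin-2-yl)phloroglucinol core with C2'' already set, and that is the hardest part of the molecule. The pivalate on A1 must finally be removed with base, which endangers C2.
- Comparison: for ring C this road is as good as the chosen plan, which uses the same closure as its finishing sequence (steps 11 and 12). The chosen plan adds a defined origin for ring A and C2'' from 1, and a benzyl carbonate in place of the pivalate so that the last step is neutral.

**Alternative 2:** The cut is C2–C3. Diazoketone A4 loses nitrogen under a chiral dirhodium tetracarboxylate, and the carbenoid at C3 inserts into the benzylic C–H bond of the ring B ether to give A3.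
- Merits: ring C and C2 arise in one catalytic step from an achiral benzyl ether, under neutral conditions and late in the route. In step economy for ring C it is better than the two-step Mitsunobu and acylation pair.
- Weak points: closure to a six-membered ring competes with ylide formation at the ether oxygen followed by a 1,2-shift to a five-membered ketone, with addition to the electron-rich ring, and with insertion next to nitrogen. Enantiocontrol in such chromanone-forming insertions is uncertain, and the catalyst must override any bias from C2''. The core with C2'' is again presupposed.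
- Comparison: the chosen plan is longer at ring C but transfers C2 from an alcohol of secure configuration with no positional ambiguity.

**Alternative 3:** The cut is C5–C6. Base turns the side-chain ketone of pyranone ester A6 into its dienolate; C6 attacks the ester carbonyl, and ring A closes and aromatises to A5.
- Merits: no bond is made to a hindered aromatic carbon, the piperidine enters as a homologated pipecolate, and the 5,7-diol appears without phenol protecting groups. In protecting-group economy it is better than the chosen plan.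
- Weak points: the base needed for the Claisen closure acts on a 2-aryl-dihydropyranone, which can open by retro-oxa-Michael reaction and scramble C2. C6 is the more hindered of the enolisable positions, and lactonisation competes. The product carries free phenols while nitrogen still needs deprotection and methylation, which invites Mannich reaction at C8.
- Comparison: the chosen plan spends steps on phenol protection but builds ring A thermally without base, with regiochemistry fixed by ynol ether polarisation, and never exposes C2 to base.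

Key step: step 4

Assumption: flavanone locants are used (O1, C2–C4, C4a, C5–C8, C8a; ring B primed, piperidine double-primed), and the target is read as the (2S,2''S) isomer.

## Route

Step 1
Reactants: 1 (2S)-1-(tert-butoxycarbonyl)piperidine-2-carboxylic acid (N-Boc-L-pipecolic acid)
Product: 2 1-tert-butyl 2-methyl (2S)-piperidine-1,2-dicarboxylate
Conditions: MeI, K2CO3, DMF, rt
Reagents that add atoms: iodomethane, CI
Why: SN2 O-alkylation of the carboxylate; the urethane-protected α-centre is not enolised by carbonate, so C2'' should pass unchanged.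

Step 2
Reactants: 2 1-tert-butyl 2-methyl (2S)-piperidine-1,2-dicarboxylate
Product: 5 tert-butyl (2S)-2-{[tri(propan-2-yl)silyloxy]ethynyl}piperidine-1-carboxylate, via lithium dibromoenolate 3 (not isolated), via lithium ynolate 4 (not isolated)
Conditions: CH2Br2, lithium 2,2,6,6-tetramethylpiperidide, THF, −78 °C; n-BuLi, −78 °C → rt; i-Pr3SiCl, 0 °C → rt
Reagents that add atoms: dibromomethane, BrCBr; chlorotriisopropylsilane, CC(C)[Si](Cl)(C(C)C)C(C)C
Why: Kowalski ester homologation: dibromomethyllithium adds to the ester, the dibromoketone is held as enolate 3 (which also keeps C2''–H from being enolised), and bromine–lithium exchange triggers the 1,2-shift of the piperidinyl carbon with retention to ynolate 4. The bulky silyl chloride should silylate 4 on oxygen, and the N–H-free Boc group should tolerate the cold alkyllithium.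

Step 3
Reactants: 6 3-ethoxycyclobut-2-en-1-one; 7 (4-methoxyphenyl)methanol
Product: 8 3-[(4-methoxybenzyl)oxy]cyclobut-2-en-1-one
Conditions: CSA (5 mol%), PhMe, 40 °C, reduced pressure (−EtOH)
Reagents that add atoms: none
Why: Acid-catalysed alkoxy exchange of a vinylogous ester by addition–elimination at C3, driven by removal of ethanol; a low loading of sulfonic acid should keep 7 from self-etherifying.

Step 4
Reactants: 5 tert-butyl (2S)-2-{[tri(propan-2-yl)silyloxy]ethynyl}piperidine-1-carboxylate; 8 3-[(4-methoxybenzyl)oxy]cyclobut-2-en-1-one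
Product: 13 tert-butyl (2S)-2-[2-hydroxy-4-(4-methoxybenzyloxy)-6-(triisopropylsilyloxy)phenyl]piperidine-1-carboxylate, via vinylketene 9 (not isolated), via 4-vinylcyclobutenone 10 (not isolated), via dienylketene 11 (not isolated), via cyclohexadienone 12 (not isolated)
Conditions: PhMe (degassed), 80 °C, then 110 °C, sealed vessel
Reagents that add atoms: none
Why: This is a Danheiser benzannulation of a cyclobutenone with a siloxyalkyne, the closest known reaction type, applied here to a 3-alkoxycyclobutenone and an α-branched ynol ether. Heating opens 8 by four-electron electrocyclic ring opening to vinylketene 9; the nucleophilic, piperidine-bearing carbon of 5 attacks the ketene carbonyl carbon in a regioselective (2+2) cycloaddition that forms C6–C7 and C4a–C5 and gives 10. A second four-electron opening gives dienylketene 11, and ring A closes by six-electron electrocyclisation at C7–C8 to dienone 12, which tautomerises to phenol 13. No stereocentre is created: C2'' is neither enolisable nor part of the pericyclic array, and the transient sp3 centre of 10 is erased on aromatisation. The selectivity needed is regiochemical and is set by the polarisation of the ynol ether, which places C6 between the new hydroxyl on C7 and the silyloxy carbon C5 and leaves the PMB ether on C8a para to the piperidine. The carbamate is stable at these temperatures, and the hindered phenol of 13 should be a poor trap for 9.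

Step 5
Reactants: 13 tert-butyl (2S)-2-[2-hydroxy-4-(4-methoxybenzyloxy)-6-(triisopropylsilyloxy)phenyl]piperidine-1-carboxylate
Product: 16 tert-butyl (2S)-2-[2,6-bis(benzyloxy)-4-(4-methoxybenzyloxy)phenyl]piperidine-1-carboxylate, via resorcinol 14 (not isolated), via monobenzyl ether 15 (not isolated)
Conditions: Bu4NF, THF, 0 °C; then BnBr, K2CO3, DMF, rt → 50 °C
Reagents that add atoms: benzyl bromide, BrCc1ccccc1
Why: Fluoride cleaves the aryl silyl ether to symmetric resorcinol 14, and Williamson etherification through 15 benzylates both phenols; making O5 and O7 identical removes any later regiochemical question.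

Step 6
Reactants: 16 tert-butyl (2S)-2-[2,6-bis(benzyloxy)-4-(4-methoxybenzyloxy)phenyl]piperidine-1-carboxylate
Product: 17 (2S)-2-[2,6-bis(benzyloxy)-4-(4-methoxybenzyloxy)phenyl]-1-methylpiperidine
Conditions: LiAlH4, THF, reflux; aqueous NaOH work-up
Reagents that add atoms: none
Why: Hydride reduction of an N,N-disubstituted carbamate to the N-methyl amine (loss of tert-butoxide, then reduction of the formamide); the ethers are inert, and the basic amine is the form of C2''–N that best resists the acid used later.

Step 7
Reactants: 17 (2S)-2-[2,6-bis(benzyloxy)-4-(4-methoxybenzyloxy)phenyl]-1-methylpiperidine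
Product: 18 3,5-bis(benzyloxy)-4-[(2S)-1-methylpiperidin-2-yl]phenol
Conditions: CF3CO2H, Et3SiH, CH2Cl2, 0 °C; aq. NaHCO3
Reagents that add atoms: none
Why: Acidolysis of the aryl PMB ether with silane capture of the benzylic cation; benzyl aryl ethers need much stronger acid, and the protonated amine should not ionise at C2''.

Step 8
Reactants: 19 4-hydroxybenzoic acid
Product: 20 4-{[(benzyloxy)carbonyl]oxy}benzoic acid
Conditions: BnOCOCl, aq. NaOH, 0 °C; then HCl to pH 2
Reagents that add atoms: benzyl chloroformate, O=C(Cl)OCc1ccccc1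
Why: Schotten–Baumann acylation of the phenoxide; the carbonate is the electron-withdrawing, hydrogenolysable mask for O4'.

Step 9
Reactants: 20 4-{[(benzyloxy)carbonyl]oxy}benzoic acid
Product: 23 tert-butyl 3-(4-{[(benzyloxy)carbonyl]oxy}phenyl)-3-oxopropanoate, via acid chloride 21 (not isolated), via acylmalonate 22 (not isolated)
Conditions: (COCl)2, DMF (cat.), CH2Cl2, 0 °C → rt; evaporate; KO2CCH2CO2t-Bu, MgCl2, Et3N, MeCN, 0 °C → rt; aq. citric acid
Reagents that add atoms: potassium 3-(tert-butoxy)-3-oxopropanoate, CC(C)(C)OC(=O)CC(=O)[O-].[K+]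
Why: Magnesium-mediated C-acylation of a malonate half-ester by 21, then decarboxylation of 22 on acidic work-up (malonate route to β-keto esters); the weakly basic conditions should leave the aryl carbonate alone.

Step 10
Reactants: 23 tert-butyl 3-(4-{[(benzyloxy)carbonyl]oxy}phenyl)-3-oxopropanoate
Product: 24 tert-butyl (3R)-3-(4-{[(benzyloxy)carbonyl]oxy}phenyl)-3-hydroxypropanoate
Conditions: RuCl[(R,R)-TsDPEN](p-cymene) (1 mol%), HCO2H–Et3N (5:2), EtOAc, rt
Reagents that add atoms: none
Why: Noyori–Ikariya asymmetric transfer hydrogenation of an aryl ketone; the (R,R) catalyst should give the (R)-carbinol for this priority pattern (OH > aryl > CH2), and formic acid–triethylamine is compatible with the carbonate and the tert-butyl ester.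

Step 11
Reactants: 18 3,5-bis(benzyloxy)-4-[(2S)-1-methylpiperidin-2-yl]phenol; 24 tert-butyl (3R)-3-(4-{[(benzyloxy)carbonyl]oxy}phenyl)-3-hydroxypropanoate
Product: 25 tert-butyl (3S)-3-{3,5-bis(benzyloxy)-4-[(2S)-1-methylpiperidin-2-yl]phenoxy}-3-(4-{[(benzyloxy)carbonyl]oxy}phenyl)propanoate
Conditions: PPh3, DIAD, THF, 0 °C → rt
Reagents that add atoms: none
Why: Mitsunobu etherification: the phenoxide displaces the alkoxyphosphonium of 24 by SN2 with inversion, so (R)-24 gives the (S)-ether that becomes C2. The electron-withdrawing carbonate on ring B disfavours ionisation of the benzylic centre and so protects stereochemical fidelity.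

Step 12
Reactants: 25 tert-butyl (3S)-3-{3,5-bis(benzyloxy)-4-[(2S)-1-methylpiperidin-2-yl]phenoxy}-3-(4-{[(benzyloxy)carbonyl]oxy}phenyl)propanoate
Product: 28 benzyl 4-{(2S)-5,7-bis(benzyloxy)-6-[(2S)-1-methylpiperidin-2-yl]-4-oxochroman-2-yl}phenyl carbonate, via carboxylic acid 26 (not isolated), via mixed anhydride 27 (not isolated)
Conditions: CF3CO2H, PhSMe, CH2Cl2, 0 °C → rt; evaporate; (CF3CO)2O, CH2Cl2, 0 °C; aq. NaHCO3
Reagents that add atoms: none
Why: Acidolysis of the tert-butyl ester gives 26, the anhydride converts it into 27, and intramolecular Friedel–Crafts acylation of the strongly activated ring closes ring C at C4–C4a (six-membered ring; either ortho carbon gives the same product). C2 is not involved, the amine is protected as its ammonium salt, and the sulfide scavenges tert-butyl cations that could otherwise alkylate ring A.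

Step 13
Reactants: 28 benzyl 4-{(2S)-5,7-bis(benzyloxy)-6-[(2S)-1-methylpiperidin-2-yl]-4-oxochroman-2-yl}phenyl carbonate
Product: 29 (2S)-5,7-dihydroxy-2-(4-hydroxyphenyl)-6-[(2S)-1-methylpiperidin-2-yl]chroman-4-one
Conditions: H2 (1 atm), Pd/C, EtOAc–MeOH, rt
Reagents that add atoms: none
Why: Hydrogenolysis of the two benzyl ethers and the benzyl carbonate (which loses CO2) under neutral conditions, so neither C2 nor C2''–N is put at risk; benzyl–oxygen bonds should cleave faster than the cyclic benzylic C2–O1 and C2''–N bonds.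

## Compound list

1 | (2S)-1-(tert-butoxycarbonyl)piperidine-2-carboxylic acid | CC(C)(C)OC(=O)N1CCCC[C@H]1C(=O)O | starting material
2 | 1-tert-butyl 2-methyl (2S)-piperidine-1,2-dicarboxylate | CC(C)(C)OC(=O)N1CCCC[C@H]1C(=O)OC | intermediate
3 | lithium 2,2-dibromo-1-[(2S)-1-(tert-butoxycarbonyl)piperidin-2-yl]ethen-1-olate | CC(C)(C)OC(=O)N1CCCC[C@H]1C([O-])=C(Br)Br.[Li+] | intermediate (not isolated)
4 | lithium 2-[(2S)-1-(tert-butoxycarbonyl)piperidin-2-yl]ethyn-1-olate | CC(C)(C)OC(=O)N1CCCC[C@H]1C#C[O-].[Li+] | intermediate (not isolated)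
5 | tert-butyl (2S)-2-{[tri(propan-2-yl)silyloxy]ethynyl}piperidine-1-carboxylate | CC(C)(C)OC(=O)N1CCCC[C@H]1C#CO[Si](C(C)C)(C(C)C)C(C)C | intermediate
6 | 3-ethoxycyclobut-2-en-1-one | CCOC1=CC(=O)C1 | starting material
7 | (4-methoxyphenyl)methanol | COc1ccc(CO)cc1 | starting material
8 | 3-[(4-methoxybenzyl)oxy]cyclobut-2-en-1-one | O=C1C=C(OCc2ccc(OC)cc2)C1 | intermediate
9 | 3-[(4-methoxybenzyl)oxy]buta-1,3-dien-1-one | O=C=CC(=C)OCc1ccc(OC)cc1 | intermediate (not isolated)
10 | tert-butyl (2S)-2-{3-[1-(4-methoxybenzyloxy)ethenyl]-4-oxo-2-(triisopropylsilyloxy)cyclobut-1-en-1-yl}piperidine-1-carboxylate (both epimers at the ring sp3 carbon) | CC(C)(C)OC(=O)N1CCCC[C@H]1C1=C(O[Si](C(C)C)(C(C)C)C(C)C)C(C(=C)OCc2ccc(OC)cc2)C1=O | intermediate (not isolated)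
11 | tert-butyl (2S)-2-[(3E)-5-(4-methoxybenzyloxy)-1-oxo-3-(triisopropylsilyloxy)hexa-1,3,5-trien-2-yl]piperidine-1-carboxylate | CC(C)(C)OC(=O)N1CCCC[C@H]1C(=C=O)/C(O[Si](C(C)C)(C(C)C)C(C)C)=C\C(=C)OCc1ccc(OC)cc1 | intermediate (not isolated)
12 | tert-butyl (2S)-2-[4-(4-methoxybenzyloxy)-6-oxo-2-(triisopropylsilyloxy)cyclohexa-1,3-dien-1-yl]piperidine-1-carboxylate | CC(C)(C)OC(=O)N1CCCC[C@H]1C1=C(O[Si](C(C)C)(C(C)C)C(C)C)C=C(OCc2ccc(OC)cc2)CC1=O | intermediate (not isolated)
13 | tert-butyl (2S)-2-[2-hydroxy-4-(4-methoxybenzyloxy)-6-(triisopropylsilyloxy)phenyl]piperidine-1-carboxylate | CC(C)(C)OC(=O)N1CCCC[C@H]1c1c(O[Si](C(C)C)(C(C)C)C(C)C)cc(OCc2ccc(OC)cc2)cc1O | intermediate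
14 | tert-butyl (2S)-2-[2,6-dihydroxy-4-(4-methoxybenzyloxy)phenyl]piperidine-1-carboxylate | CC(C)(C)OC(=O)N1CCCC[C@H]1c1c(O)cc(OCc2ccc(OC)cc2)cc1O | intermediate (not isolated)
15 | tert-butyl (2S)-2-[2-(benzyloxy)-6-hydroxy-4-(4-methoxybenzyloxy)phenyl]piperidine-1-carboxylate | CC(C)(C)OC(=O)N1CCCC[C@H]1c1c(OCc2ccccc2)cc(OCc2ccc(OC)cc2)cc1O | intermediate (not isolated)
16 | tert-butyl (2S)-2-[2,6-bis(benzyloxy)-4-(4-methoxybenzyloxy)phenyl]piperidine-1-carboxylate | CC(C)(C)OC(=O)N1CCCC[C@H]1c1c(OCc2ccccc2)cc(OCc2ccc(OC)cc2)cc1OCc1ccccc1 | intermediate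
17 | (2S)-2-[2,6-bis(benzyloxy)-4-(4-methoxybenzyloxy)phenyl]-1-methylpiperidine | CN1CCCC[C@H]1c1c(OCc2ccccc2)cc(OCc2ccc(OC)cc2)cc1OCc1ccccc1 | intermediate
18 | 3,5-bis(benzyloxy)-4-[(2S)-1-methylpiperidin-2-yl]phenol | CN1CCCC[C@H]1c1c(OCc2ccccc2)cc(O)cc1OCc1ccccc1 | intermediate
19 | 4-hydroxybenzoic acid | O=C(O)c1ccc(O)cc1 | starting material
20 | 4-{[(benzyloxy)carbonyl]oxy}benzoic acid | O=C(O)c1ccc(OC(=O)OCc2ccccc2)cc1 | intermediate
21 | 4-{[(benzyloxy)carbonyl]oxy}benzoyl chloride | O=C(Cl)c1ccc(OC(=O)OCc2ccccc2)cc1 | intermediate (not isolated)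
22 | 2-(4-{[(benzyloxy)carbonyl]oxy}benzoyl)-3-(tert-butoxy)-3-oxopropanoic acid (racemic, present as its magnesium salt) | CC(C)(C)OC(=O)C(C(=O)O)C(=O)c1ccc(OC(=O)OCc2ccccc2)cc1 | intermediate (not isolated)
23 | tert-butyl 3-(4-{[(benzyloxy)carbonyl]oxy}phenyl)-3-oxopropanoate | CC(C)(C)OC(=O)CC(=O)c1ccc(OC(=O)OCc2ccccc2)cc1 | intermediate
24 | tert-butyl (3R)-3-(4-{[(benzyloxy)carbonyl]oxy}phenyl)-3-hydroxypropanoate | CC(C)(C)OC(=O)C[C@@H](O)c1ccc(OC(=O)OCc2ccccc2)cc1 | intermediate
25 | tert-butyl (3S)-3-{3,5-bis(benzyloxy)-4-[(2S)-1-methylpiperidin-2-yl]phenoxy}-3-(4-{[(benzyloxy)carbonyl]oxy}phenyl)propanoate | CN1CCCC[C@H]1c1c(OCc2ccccc2)cc(O[C@@H](CC(=O)OC(C)(C)C)c2ccc(OC(=O)OCc3ccccc3)cc2)cc1OCc1ccccc1 | intermediate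
26 | (3S)-3-{3,5-bis(benzyloxy)-4-[(2S)-1-methylpiperidin-2-yl]phenoxy}-3-(4-{[(benzyloxy)carbonyl]oxy}phenyl)propanoic acid | CN1CCCC[C@H]1c1c(OCc2ccccc2)cc(O[C@@H](CC(=O)O)c2ccc(OC(=O)OCc3ccccc3)cc2)cc1OCc1ccccc1 | intermediate (not isolated)
27 | (3S)-3-{3,5-bis(benzyloxy)-4-[(2S)-1-methylpiperidin-2-yl]phenoxy}-3-(4-{[(benzyloxy)carbonyl]oxy}phenyl)propanoic trifluoroacetic anhydride | CN1CCCC[C@H]1c1c(OCc2ccccc2)cc(O[C@@H](CC(=O)OC(=O)C(F)(F)F)c2ccc(OC(=O)OCc3ccccc3)cc2)cc1OCc1ccccc1 | intermediate (not isolated)
28 | benzyl 4-{(2S)-5,7-bis(benzyloxy)-6-[(2S)-1-methylpiperidin-2-yl]-4-oxochroman-2-yl}phenyl carbonate | CN1CCCC[C@H]1c1c(OCc3ccccc3)cc2c(c1OCc1ccccc1)C(=O)C[C@@H](c1ccc(OC(=O)OCc3ccccc3)cc1)O2 | intermediate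
29 | (2S)-5,7-dihydroxy-2-(4-hydroxyphenyl)-6-[(2S)-1-methylpiperidin-2-yl]chroman-4-one | CN1CCCC[C@H]1c1c(O)cc2c(c1O)C(=O)C[C@@H](c1ccc(O)cc1)O2 | target

## Step count and least certain steps

Total: 13 steps. Longest linear sequence: 9 steps (1, 2, 4, 5, 6, 7, 11, 12, 13).

**Step 4 (key step).** The most likely failure is that cycloaddition at the α-branched alkyne carbon is slower than self-condensation of the vinylketene or thermal decay of the ynol ether; the cascade may also stall before the final electrocyclisation, or the product phenol may be acylated by the ketene. The fallback gives up building ring A on the stereocentre and sets C2'' by auxiliary control on a preformed ring; it sets out from 7 and returns at 17. Mitsunobu alkylation of the 4-hydroxyl of 2,4,6-trihydroxybenzaldehyde (the most acidic and not hydrogen-bonded) with 7 gives 2,6-dihydroxy-4-(4-methoxybenzyloxy)benzaldehyde F1. Double benzylation gives 2,6-bis(benzyloxy)-4-(4-methoxybenzyloxy)benzaldehyde F2. Condensation with (R)-tert-butanesulfinamide and Ti(OEt)4 gives the (R)-N-sulfinyl aldimine F3. Addition of 4-chlorobutylmagnesium bromide in CH2Cl2 through the chelated chair transition state should give the (S)-configured chloro sulfinamide F4. KN(SiMe3)2 closes the ring to the N-sulfinyl piperidine F5, and brief HCl in methanol at 0 °C frees the secondary amine (2S)-2-[2,6-bis(benzyloxy)-4-(4-methoxybenzyloxy)phenyl]piperidine F6. Reductive methylation with aqueous formaldehyde and NaBH(OAc)3 gives 17.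

**Step 2.** The most likely failure is attack of the alkyllithium on the carbamate, partial enolisation at C2'' before the ketone is secured as its enolate, or silylation on carbon instead of oxygen. The fallback reaches the ynolate by oxidation of an acetylide; it sets out from 2 and returns at 5. Reduction with i-Bu2AlH at −78 °C gives tert-butyl (2S)-2-formylpiperidine-1-carboxylate F7. Ohira–Bestmann homologation gives tert-butyl (2S)-2-ethynylpiperidine-1-carboxylate F8. Deprotonation with LiN(SiMe3)2 and oxidation of the acetylide with LiOOt-Bu gives ynolate 4, which is silylated with i-Pr3SiOTf to give 5.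

**Step 3.** The most likely failure is acid-promoted self-condensation of the benzylic alcohol, or loss of the strained vinylogous ester before the exchange equilibrium is driven over. The fallback replaces exchange by alkylation of the parent vinylogous acid; it sets out from 6 and returns at 8. Cold aqueous HCl hydrolyses 6 to cyclobutane-1,3-dione F9, which is O-alkylated with 7 under Mitsunobu conditions (PPh3, DIAD) to give 8.

**Step 11.** The most likely failure is loss of stereochemical fidelity through ionisation of the benzylic alkoxyphosphonium, elimination to the cinnamate, or carbonate transfer to the phenoxide. The fallback closes ring C from the other side and sets C2 by separation; it sets out from 18 and returns at 29.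
- C-acetylation with Ac2O and BF3·OEt2 gives 1-{2,4-bis(benzyloxy)-6-hydroxy-3-[(2S)-1-methylpiperidin-2-yl]phenyl}ethan-1-one F10.
- Claisen–Schmidt condensation with 4-(benzyloxy)benzaldehyde and KOH gives the chalcone F11.
- Oxa-Michael cyclisation with NaOAc in ethanol gives the flavanone as two C2 epimers. These are diastereomers because C2'' is fixed; they are separated, and the unwanted one is re-equilibrated through the chalcone. This gives (2S)-5,7-bis(benzyloxy)-2-[4-(benzyloxy)phenyl]-6-[(2S)-1-methylpiperidin-2-yl]chroman-4-one F12.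
- Hydrogenolysis as in step 13 gives 29.

**Step 12.** The most likely failure is alkylation of ring A by tert-butyl cations, trifluoroacetylation of ring A before ring closure, or acid-promoted ionisation of the benzylic C2–O bond during the long acid exposure. The fallback changes the carboxyl mask so that the acid is freed without acid or carbocations and only the short acylation remains; it sets out from 20 and 18 and returns at 26.
- Acid 20 is converted as in step 9, with potassium allyl malonate, into prop-2-en-1-yl 3-(4-{[(benzyloxy)carbonyl]oxy}phenyl)-3-oxopropanoate F13.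
- Transfer hydrogenation as in step 10 gives the allyl (3R)-hydroxy ester F14.
- Mitsunobu reaction with 18 gives the allyl (3S)-aryloxy ester F15.
- Pd(PPh3)4 with PhSiH3 removes the allyl group to give isolated 26, which is cyclised by short exposure to (CF3CO)2O at 0 °C to 28.

## Further compounds

F1 | step 4 | 2,6-dihydroxy-4-(4-methoxybenzyloxy)benzaldehyde | O=Cc1c(O)cc(OCc2ccc(OC)cc2)cc1O
F2 | step 4 | 2,6-bis(benzyloxy)-4-(4-methoxybenzyloxy)benzaldehyde | O=Cc1c(OCc2ccccc2)cc(OCc2ccc(OC)cc2)cc1OCc1ccccc1
F3 | step 4 | (R)-N-[(E)-2,6-bis(benzyloxy)-4-(4-methoxybenzyloxy)benzylidene]-2-methylpropane-2-sulfinamide | CC(C)(C)[S@@](=O)/N=C/c1c(OCc2ccccc2)cc(OCc2ccc(OC)cc2)cc1OCc1ccccc1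
F4 | step 4 | (R)-N-{(1S)-1-[2,6-bis(benzyloxy)-4-(4-methoxybenzyloxy)phenyl]-5-chloropentyl}-2-methylpropane-2-sulfinamide | CC(C)(C)[S@@](=O)N[C@@H](CCCCCl)c1c(OCc2ccccc2)cc(OCc2ccc(OC)cc2)cc1OCc1ccccc1
F5 | step 4 | (2S)-2-[2,6-bis(benzyloxy)-4-(4-methoxybenzyloxy)phenyl]-1-[(R)-tert-butylsulfinyl]piperidine | CC(C)(C)[S@@](=O)N1CCCC[C@H]1c1c(OCc2ccccc2)cc(OCc2ccc(OC)cc2)cc1OCc1ccccc1
F6 | step 4 | (2S)-2-[2,6-bis(benzyloxy)-4-(4-methoxybenzyloxy)phenyl]piperidine | N1CCCC[C@H]1c1c(OCc2ccccc2)cc(OCc2ccc(OC)cc2)cc1OCc1ccccc1
F7 | step 2 | tert-butyl (2S)-2-formylpiperidine-1-carboxylate | CC(C)(C)OC(=O)N1CCCC[C@H]1C=O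
F8 | step 2 | tert-butyl (2S)-2-ethynylpiperidine-1-carboxylate | CC(C)(C)OC(=O)N1CCCC[C@H]1C#C
F9 | step 3 | cyclobutane-1,3-dione | O=C1CC(=O)C1
F10 | step 11 | 1-{2,4-bis(benzyloxy)-6-hydroxy-3-[(2S)-1-methylpiperidin-2-yl]phenyl}ethan-1-one | CN1CCCC[C@H]1c1c(OCc2ccccc2)cc(O)c(C(C)=O)c1OCc1ccccc1
F11 | step 11 | (2E)-1-{2,4-bis(benzyloxy)-6-hydroxy-3-[(2S)-1-methylpiperidin-2-yl]phenyl}-3-[4-(benzyloxy)phenyl]prop-2-en-1-one | CN1CCCC[C@H]1c1c(OCc2ccccc2)cc(O)c(C(=O)/C=C/c2ccc(OCc3ccccc3)cc2)c1OCc1ccccc1
F12 | step 11 | (2S)-5,7-bis(benzyloxy)-2-[4-(benzyloxy)phenyl]-6-[(2S)-1-methylpiperidin-2-yl]chroman-4-one | CN1CCCC[C@H]1c1c(OCc3ccccc3)cc2c(c1OCc1ccccc1)C(=O)C[C@@H](c1ccc(OCc3ccccc3)cc1)O2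
F13 | step 12 | prop-2-en-1-yl 3-(4-{[(benzyloxy)carbonyl]oxy}phenyl)-3-oxopropanoate | C=CCOC(=O)CC(=O)c1ccc(OC(=O)OCc2ccccc2)cc1
F14 | step 12 | prop-2-en-1-yl (3R)-3-(4-{[(benzyloxy)carbonyl]oxy}phenyl)-3-hydroxypropanoate | C=CCOC(=O)C[C@@H](O)c1ccc(OC(=O)OCc2ccccc2)cc1
F15 | step 12 | prop-2-en-1-yl (3S)-3-{3,5-bis(benzyloxy)-4-[(2S)-1-methylpiperidin-2-yl]phenoxy}-3-(4-{[(benzyloxy)carbonyl]oxy}phenyl)propanoate | CN1CCCC[C@H]1c1c(OCc2ccccc2)cc(O[C@@H](CC(=O)OCC=C)c2ccc(OC(=O)OCc3ccccc3)cc2)cc1OCc1ccccc1
A1 | alternative 1 | (S)-5,7-bis(benzyloxy)-6-[(S)-1-methylpiperidin-2-yl]-2-[4-(pivaloyloxy)phenyl]chroman-4-one | CN1CCCC[C@H]1c1c(OCc3ccccc3)cc2c(c1OCc1ccccc1)C(=O)C[C@@H](c1ccc(OC(=O)C(C)(C)C)cc1)O2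
A2 | alternative 1 | (3S)-3-{3,5-bis(benzyloxy)-4-[(2S)-1-methylpiperidin-2-yl]phenoxy}-3-[4-(pivaloyloxy)phenyl]propanoic acid | CN1CCCC[C@H]1c1c(OCc2ccccc2)cc(O[C@@H](CC(=O)O)c2ccc(OC(=O)C(C)(C)C)cc2)cc1OCc1ccccc1
A3 | alternative 2 | tert-butyl (S)-2-{(S)-5,7-bis(tert-butyldimethylsilyloxy)-2-[4-(tert-butyldimethylsilyloxy)phenyl]-4-oxochroman-6-yl}piperidine-1-carboxylate | CC(C)(C)OC(=O)N1CCCC[C@H]1c1c(O[Si](C)(C)C(C)(C)C)cc2c(c1O[Si](C)(C)C(C)(C)C)C(=O)C[C@@H](c1ccc(O[Si](C)(C)C(C)(C)C)cc1)O2
A4 | alternative 2 | tert-butyl (2S)-2-{2,6-bis(tert-butyldimethylsilyloxy)-3-(2-diazoacetyl)-4-[4-(tert-butyldimethylsilyloxy)benzyloxy]phenyl}piperidine-1-carboxylate | CC(C)(C)OC(=O)N1CCCC[C@H]1c1c(O[Si](C)(C)C(C)(C)C)cc(OCc2ccc(O[Si](C)(C)C(C)(C)C)cc2)c(C(=O)C=[N+]=[N-])c1O[Si](C)(C)C(C)(C)C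
A5 | alternative 3 | tert-butyl (S)-2-{(S)-2-[4-(benzyloxy)phenyl]-5,7-dihydroxy-4-oxochroman-6-yl}piperidine-1-carboxylate | CC(C)(C)OC(=O)N1CCCC[C@H]1c1c(O)cc2c(c1O)C(=O)C[C@@H](c1ccc(OCc3ccccc3)cc1)O2
A6 | alternative 3 | methyl (2S)-2-[4-(benzyloxy)phenyl]-6-{3-[(2S)-1-(tert-butoxycarbonyl)piperidin-2-yl]-2-oxopropyl}-4-oxo-3,4-dihydro-2H-pyran-5-carboxylate | CC(C)(C)OC(=O)N1CCCC[C@H]1CC(=O)CC1=C(C(=O)OC)C(=O)C[C@@H](c2ccc(OCc3ccccc3)cc2)O1
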